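## The problem

The target is a spiro[5.5]undecane of the chamigrene type. Ring A (C6–C1H2–C2HBr–C3(CH3)Cl–C4H2–C5H2) and ring B (C6–C7(=C14H2)–C8(=O)–C9H=C10Br–C11(CH3)2) share the quaternary carbon C6, which sits next to a second fully substituted carbon, C11. There are three stereocentres, C2 (S), C3 (S) and C6 (S). Bromine and chlorine are trans, and bromine lies on the face of ring A that C11 occupies. C6 is stereogenic only because ring A is unsymmetrical, and its two ring B arms are of similar size, so C6 cannot be trusted to steer a reagent to one face of ring A. C2 and C3 are tied to each other, because a bromonium ion across C2–C3 takes up chloride anti at the tertiary carbon. The secondary bromide beside a tertiary chloride eliminates with base and ionises with Lewis acids, the β-bromoenone is open to addition–elimination, and the cross-conjugated α-methylene ketone is a strong Michael acceptor, so C14 should come last. The feature that opens ring B is that C11, with two methyl groups and a place next to C6, is the tertiary radical of an isopropenyl group, while C8(=O)–C9H=C10Br is what an ynone with bromine on its β-carbon becomes once it has accepted that radical inside a ring that forbids loss of the bromine atom.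

## Retrosynthesis

**C7=C14.** The exocyclic methylene of 22 is removed first, leaving spiro bromoenone 18. Ketone 18 can enolise only toward C7 (C9 is vinylic, C11 quaternary), so a Mannich reaction and amine elimination through 20 is regiochemically unambiguous. Putting this last keeps the most electrophilic group out of every earlier step.

**C10–C11 (key cut).** Cutting C10–C11 of 18 opens ring B to bromoynone 17, in which C6 carries an isopropenyl group and a 4-bromo-2-oxobut-3-ynyl arm. The neighbouring cuts are poorer. A C8–C9 or C9=C10 cut leads to 1,3-diketone chemistry, which is expected to put the halogen on the less hindered carbonyl carbon, C8. A cut at C6 requires the spiro centre to be made on a finished ring B. The chosen cut removes a ring and one quaternary carbon and brings the vinyl bromide in with the ring. The forward reaction must transfer a hydrogen atom to the alkene only, close 6-endo, and leave three carbon–halogen bonds alone.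

**C8–C9.** Bromoynone 17 comes from silyl ynone 16, and 16 from dimethylamide 15 and a metalated silylacetylene. Bromine is put on the alkyne in the last step before cyclisation, so the bromoalkyne meets no other reagent.

**C3–Cl and C2–Br.** Amide 15 is traced to alkene 12 through bromohydrin 14 and epoxide 13. Direct bromochlorination of 12 would not distinguish the faces of ring A, since the isopropenyl and acetamide arms on C6 are of like size. The face is therefore chosen by a chiral dioxirane (13). Bromide then enters C2 with inversion (14), and chloride replaces the C3 hydroxyl with retention through the bromonium ion (15). The dioxirane must prefer the trisubstituted alkene to the isopropenyl group, and bromide must attack the secondary carbon.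

**C3–CH3 and the position of the ring alkene.** Alkene 12 comes from enol triflate 11 by methyl cross-coupling, and 11 from enone 9 by conjugate reduction with trapping of the regiodefined enolate 10. A saturated C3 ketone would be achiral; the enone-to-triflate route never passes through it, so the configuration at C6 is kept. Enone 9 comes from cyclohexene 8 by oxidation of its only allylic methylene.

**C6–C7.** Amide 8 is the Eschenmoser–Claisen product of allylic alcohol 5 and amide acetal 6. The rearrangement sets C6 by chirality transfer and fixes which arm of ring A carries the alkene. The amide acetal is preferred to an orthoester because it needs no acid, which the dienyl carbinol would not tolerate well. Alcohol 5 comes from dienone 4 by Corey–Bakshi–Shibata reduction, and 4 from vinylogous ester 1 and Grignard reagent 2.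

## Roads not taken

**Alternative 1:** The cut is again C2–Br and the C3 heteroatom bond, but with ring B complete and C7 as a tertiary carbinol. An electrophilic bromine source forms the bromonium ion on C2=C3, and the C7 hydroxyl opens it at C3 to give bromo ether A1, a 2-oxabicyclo[2.2.2]octane across ring A. Its merit is real: the oxygen can reach C3 from one face only, so the relay from C6 to C2 and C3 is secured by geometry. The chosen plan has to buy the same relay with a chiral reagent, and in this respect Alternative 1 is better. Its weak points are that the C7 carbinol is an extra stereocentre that must be set correctly, and that A1 must later exchange C3–O for C3–Cl with retention and lose the C7 oxygen to form the methylene, both in the presence of the β-bromoenone. It also says nothing about how ring B and its hindered vinyl bromide are made. Against it the chosen plan sets a ring B closure that installs the vinyl bromide directly, and an epoxidation on a simple monocyclic amide with no added stereocentre.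

**Alternative 2:** The cut is C6–C11. A chiral Lewis base with an electrophilic bromine source forms a bromonium ion at C10=C11, the tetrasubstituted C6=C7 alkene attacks C11, and loss of a proton from C14 gives A2 with the C7 methylene, the C10 bromide and the quaternary C6 in one step. It is the shortest way to a brominated ring B, and it delivers the C7 methylene for free, where the chosen plan spends two steps. The weak points are three. Enantioselective bromonium cyclisations are dependable mainly with arene terminators, and a tetrasubstituted alkene forming a spiro centre is a hard case. The C10 stereocentre that relays chirality to C6 is destroyed later, since C10 is sp2 in the target. And A2 still needs C8 oxidised and C9=C10 introduced next to a secondary bromide that would leave by elimination, then ring A built from the two arms and halogenated with the same facial problem. The chosen plan is longer to the spiro core but needs no redox correction of ring B.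

**Alternative 3:** The cut is C5–C6 and C1=C2. A chiral primary amine turns a racemic α-branched ring B aldehyde into an enamine that adds to a four-carbon vinyl ketone, and aldol condensation closes ring A to give spiro enone A3. The reaction class is well precedented, catalytic, and sets C6 early with both rings present. The gem-dimethyl group of ring B then offers a real steric difference between the faces of ring A, which the chosen plan lacks. The C10 ketone of A3 can enolise only toward C9, a regiodefined handle for the vinyl bromide. The weak points are that the Michael donor carbon is flanked by a quaternary carbon and should react slowly. Ring A of A3 is at the same enone stage as 9, so nothing is saved there. Ring B then needs C8 oxidation, conversion of the C10 ketone to the vinyl bromide, and methylenation, several steps where the chosen plan needs one ring closure and two finishing steps.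

Key step: step 12

Assumptions on the chemistry: the fructose-derived dioxirane is taken to attack a 1-alkylcyclohexene from the same face as a 1-arylcyclohexene; the oxazaborolidine is taken to treat the alkenyl flank of dienone 4 as the large group.

## Route

Step 1
Reactants: 1 3-ethoxycyclohex-2-en-1-one; 2 isopropenylmagnesium bromide
Product: 4 3-(prop-1-en-2-yl)cyclohex-2-en-1-one, via magnesium alkoxide 3 (not isolated)
Conditions: THF, 0 °C to rt; then 1 M HCl, 0 °C
Reagents that add atoms: water, O
Why: Stork–Danheiser sequence: 1,2-addition of the Grignard reagent to the vinylogous ester, then acid hydrolysis of the enol ether with loss of ethanol and water transposes the carbonyl group and gives the 3-alkenyl enone.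

Step 2
Reactants: 4 3-(prop-1-en-2-yl)cyclohex-2-en-1-one
Product: 5 (1S)-3-(prop-1-en-2-yl)cyclohex-2-en-1-ol
Conditions: (R)-tetrahydro-1-methyl-3,3-diphenyl-1H,3H-pyrrolo[1,2-c][1,3,2]oxazaborole ((R)-Me-CBS, 0.2 equiv), catecholborane (1.8 equiv), toluene, −78 °C
Reagents that add atoms: none
Why: Corey–Bakshi–Shibata reduction; with the dienyl flank as the large group the (R)-catalyst should deliver hydride to give the (S)-carbinol, and catecholborane at low temperature avoids hydroboration of the diene.

Step 3
Reactants: 5 (1S)-3-(prop-1-en-2-yl)cyclohex-2-en-1-ol; 6 N,N-dimethylacetamide dimethyl acetal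
Product: 8 2-[(1R)-1-(prop-1-en-2-yl)cyclohex-2-en-1-yl]-N,N-dimethylacetamide, via ketene N,O-acetal 7 (not isolated)
Conditions: xylenes, 140 °C, MeOH distilled off
Reagents that add atoms: none
Why: Eschenmoser–Claisen rearrangement; the suprafacial [3,3] shift forms C6–C7 on the ring face from which the C–O bond leaves, so the carbinol configuration is transferred to quaternary C6 and the new alkene is fixed at C1=C2, under neutral conditions that spare the dienyl alcohol.

Step 4
Reactants: 8 2-[(1R)-1-(prop-1-en-2-yl)cyclohex-2-en-1-yl]-N,N-dimethylacetamide
Product: 9 2-[(1R)-4-oxo-1-(prop-1-en-2-yl)cyclohex-2-en-1-yl]-N,N-dimethylacetamide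
Conditions: Rh2(cap)4 (dirhodium tetracaprolactamate, 1 mol %), t-BuOOH (70% aq., 5 equiv), K2CO3, CH2Cl2, rt
Reagents that add atoms: tert-butyl hydroperoxide, CC(C)(C)OO
Why: radical allylic C–H oxidation to the enone; C3 is the only allylic methylene of the ring (the other allylic carbon, C6, is quaternary), and the tert-butylperoxyl radical prefers this secondary C–H to the primary methyl C–H of the isopropenyl group, as it does in isopropenyl-bearing terpenes.

Step 5
Reactants: 9 2-[(1R)-4-oxo-1-(prop-1-en-2-yl)cyclohex-2-en-1-yl]-N,N-dimethylacetamide
Product: 11 (4S)-4-[2-(dimethylamino)-2-oxoethyl]-4-(prop-1-en-2-yl)cyclohex-1-en-1-yl trifluoromethanesulfonate, via lithium enolate 10 (not isolated)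
Conditions: L-Selectride (LiBH(s-Bu)3, 1.1 equiv), THF, −78 °C; then PhNTf2 (1.2 equiv), −78 °C to rt
Reagents that add atoms: N-phenylbis(trifluoromethanesulfonimide), O=S(=O)(N(c1ccccc1)S(=O)(=O)C(F)(F)F)C(F)(F)F; L-Selectride, [Li+].CCC(C)[BH-](C(C)CC)C(C)CC (lithium of 10 only)
Why: conjugate reduction of the β-monosubstituted cyclohexenone by the hindered borohydride gives the C2=C3 enolate regiospecifically and O-triflation fixes that double bond; the achiral saturated ketone is never formed, so C6 keeps its configuration, and the amide is too poor an electrophile to be attacked by the enolate.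

Step 6
Reactants: 11 (4S)-4-[2-(dimethylamino)-2-oxoethyl]-4-(prop-1-en-2-yl)cyclohex-1-en-1-yl trifluoromethanesulfonate
Product: 12 2-[(1S)-4-methyl-1-(prop-1-en-2-yl)cyclohex-3-en-1-yl]-N,N-dimethylacetamide
Conditions: MeZnCl (2 equiv), Pd(PPh3)4 (5 mol %), THF, 50 °C
Reagents that add atoms: methylzinc chloride, C[Zn]Cl
Why: Negishi coupling of an unhindered alkenyl triflate installs the C3 methyl group; the amide and the isopropenyl group are inert to the organozinc reagent and to palladium.

Step 7
Reactants: 12 2-[(1S)-4-methyl-1-(prop-1-en-2-yl)cyclohex-3-en-1-yl]-N,N-dimethylacetamide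
Product: 13 2-[(1S,4S,6R)-1-methyl-4-(prop-1-en-2-yl)-7-oxabicyclo[4.1.0]heptan-4-yl]-N,N-dimethylacetamide
Conditions: 1,2:4,5-di-O-isopropylidene-β-D-erythro-2,3-hexodiulo-2,6-pyranose (Shi ketone from D-fructose, 0.3 equiv), Oxone (2KHSO5·KHSO4·K2SO4, 1.4 equiv KHSO5), K2CO3, Bu4NHSO4 (cat.), MeCN/dimethoxymethane–aq. Na2B4O7/EDTA, 0 °C
Reagents that add atoms: Oxone (potassium peroxymonosulfate), [K+].[O-]S(=O)(=O)OO
Why: Shi asymmetric epoxidation; the chiral dioxirane reacts fastest and most selectively with trisubstituted alkenes and, through its spiro transition state, should place oxygen on the face of C2=C3 syn to the C7 arm (C2 R, C3 S), so the reagent and not the unbiased C6 chooses the face, while a small excess of oxidant spares the isopropenyl group.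

Step 8
Reactants: 13 2-[(1S,4S,6R)-1-methyl-4-(prop-1-en-2-yl)-7-oxabicyclo[4.1.0]heptan-4-yl]-N,N-dimethylacetamide
Product: 14 2-[(1R,3S,4S)-3-bromo-4-hydroxy-4-methyl-1-(prop-1-en-2-yl)cyclohexyl]-N,N-dimethylacetamide
Conditions: Li2NiBr4 (2 equiv), THF, 0 °C to rt; pH 7 buffer
Reagents that add atoms: dilithium tetrabromonickelate, [Li+].[Li+].[Ni+2].[Br-].[Br-].[Br-].[Br-]
Why: SN2 opening of the epoxide by soft bromide at the secondary carbon C2 with inversion (trans-diaxial, Fürst–Plattner) puts bromine anti to the C7 arm and leaves the tertiary alcohol at C3; the neutral reagent does not add HBr to the isopropenyl group.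

Step 9
Reactants: 14 2-[(1R,3S,4S)-3-bromo-4-hydroxy-4-methyl-1-(prop-1-en-2-yl)cyclohexyl]-N,N-dimethylacetamide
Product: 15 2-[(1R,3S,4S)-3-bromo-4-chloro-4-methyl-1-(prop-1-en-2-yl)cyclohexyl]-N,N-dimethylacetamide
Conditions: Ghosez's reagent (1-chloro-N,N,2-trimethylprop-1-en-1-amine, 1.5 equiv), CH2Cl2, 0 °C to rt
Reagents that add atoms: 1-chloro-N,N,2-trimethylprop-1-en-1-amine, CC(C)=C(Cl)N(C)C
Why: chlorodehydroxylation under neutral conditions; the alkoxyiminium group leaves with help from the anti bromine, and chloride opens the resulting bromonium ion at the tertiary carbon, so C3 is substituted with net retention and bromine and chlorine end up trans; no HCl is set free to add to the isopropenyl group.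

Step 10
Reactants: 15 2-[(1R,3S,4S)-3-bromo-4-chloro-4-methyl-1-(prop-1-en-2-yl)cyclohexyl]-N,N-dimethylacetamide
Product: 16 1-[(1R,3S,4S)-3-bromo-4-chloro-4-methyl-1-(prop-1-en-2-yl)cyclohexyl]-4-(trimethylsilyl)but-3-yn-2-one
Conditions: Me3SiC≡CH (3 equiv), n-BuLi (3 equiv), THF, −78 °C; BF3·OEt2 (3 equiv), −78 °C; then 15, −78 to −40 °C; aq. NH4Cl
Reagents that add atoms: (trimethylsilyl)acetylene, C#C[Si](C)(C)C
Why: Lewis-acid-promoted addition of a lithium acetylide to an N,N-dimethylamide (alkynyl ketone synthesis); the tetrahedral adduct persists until work-up, so no second addition occurs, and the weakly basic acetylide at low temperature should not eliminate the vicinal halides.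

Step 11
Reactants: 16 1-[(1R,3S,4S)-3-bromo-4-chloro-4-methyl-1-(prop-1-en-2-yl)cyclohexyl]-4-(trimethylsilyl)but-3-yn-2-one
Product: 17 4-bromo-1-[(1R,3S,4S)-3-bromo-4-chloro-4-methyl-1-(prop-1-en-2-yl)cyclohexyl]but-3-yn-2-one
Conditions: NBS (1.1 equiv), AgNO3 (0.1 equiv), acetone, rt, dark
Reagents that add atoms: N-bromosuccinimide, O=C1CCC(=O)N1Br
Why: silver-catalysed bromodesilylation of the alkynylsilane through a silver acetylide, which is much faster than attack of NBS on the isopropenyl group in a dry, non-nucleophilic solvent.

Step 12
Reactants: 17 4-bromo-1-[(1R,3S,4S)-3-bromo-4-chloro-4-methyl-1-(prop-1-en-2-yl)cyclohexyl]but-3-yn-2-one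
Product: 18 (6R,8S,9S)-4,8-dibromo-9-chloro-5,5,9-trimethylspiro[5.5]undec-3-en-2-one
Conditions: Fe(acac)3 (0.3 equiv), PhSiH3 (2.5 equiv), THF/i-PrOH 4:1, 0.01 M, slow addition of 17, 40 °C, argon
Reagents that add atoms: none
Why: Proposed new method: the iron hydride formed from Fe(acac)3 and PhSiH3 should transfer a hydrogen atom to the CH2 terminus of the isopropenyl group, the only electron-rich 1,1-disubstituted alkene present, and so generate the tertiary C11 radical next to quaternary C6. This nucleophilic radical is expected to add to C10, the β-carbon of the bromoynone, in a 6-endo-dig closure of ring B that forms C10–C11 and the second quaternary carbon. The resulting α-keto vinyl radical at C9 cannot expel the bromine atom, since that would require a cyclohexyne, and should instead take a hydrogen atom from silane or isopropanol to give the β-bromoenone. The closest known reaction type is the iron-hydride hydrogen-atom-transfer reductive coupling of alkenes with enones, including cyclisations that create quaternary carbons; an ynone carrying bromine on the attacked carbon has not been used as the acceptor. No stereocentre is formed and the ring enforces the geometry of C9=C10. The step needs 6-endo attack at C10 rather than 5-exo attack at C9, which radical polarity (attack at the electron-poor β-carbon) and the strain of a cyclopentanone with two adjacent quaternary carbons should secure. It also needs hydrogen-atom transfer to the alkene rather than to the ynone or the carbon–halogen bonds, which the preference of metal hydrides for electron-rich alkenes and slow addition at high dilution should secure.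

Step 13
Reactants: 18 (6R,8S,9S)-4,8-dibromo-9-chloro-5,5,9-trimethylspiro[5.5]undec-3-en-2-one
Product: 20 (6S,8S,9S)-4,8-dibromo-9-chloro-1-[(dimethylamino)methyl]-5,5,9-trimethylspiro[5.5]undec-3-en-2-one (both C7 epimers), via silyl dienol ether 19 (not isolated)
Conditions: TMSOTf (1.3 equiv), Et3N (2 equiv), CH2Cl2, 0 °C; then Me2N=CH2+ I− (Eschenmoser's salt, 1.5 equiv), rt; aq. NaHCO3
Reagents that add atoms: N,N-dimethylmethyleneiminium iodide, C=[N+](C)C.[I-]; trimethylsilyl trifluoromethanesulfonate, C[Si](C)(C)OS(=O)(=O)C(F)(F)F (silyl group of 19 only)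
Why: soft enolisation can occur only toward C7, and the Mannich reaction of the silyl dienol ether with the iminium salt forms C7–C14 without strong base; the new C7 stereocentre is removed in the next step and needs no control.

Step 14
Reactants: 20 (6S,8S,9S)-4,8-dibromo-9-chloro-1-[(dimethylamino)methyl]-5,5,9-trimethylspiro[5.5]undec-3-en-2-one
Product: 22 (6S,8S,9S)-4,8-dibromo-9-chloro-5,5,9-trimethyl-1-methylidenespiro[5.5]undec-3-en-2-one, via ammonium iodide 21 (not isolated)
Conditions: MeI (5 equiv), CH2Cl2, rt; then aq. NaHCO3, rt
Reagents that add atoms: iodomethane, CI (its atoms are carried by 21 only)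
Why: N-methylation and E1cB loss of trimethylamine from the β-ammonium ketone give the exocyclic enone; bicarbonate is mild enough to leave the alkyl halides and the β-bromoenone untouched.

## Compound list

1 | 3-ethoxycyclohex-2-en-1-one | CCOC1=CC(=O)CCC1 | starting material
2 | isopropenylmagnesium bromide | CC(=C)[Mg]Br | starting material
3 | bromomagnesium 3-ethoxy-1-(prop-1-en-2-yl)cyclohex-2-en-1-olate (racemic) | CCOC1=CC(O[Mg]Br)(C(C)=C)CCC1 | intermediate
4 | 3-(prop-1-en-2-yl)cyclohex-2-en-1-one | C=C(C)C1=CC(=O)CCC1 | intermediate
5 | (1S)-3-(prop-1-en-2-yl)cyclohex-2-en-1-ol | C=C(C)C1=C[C@@H](O)CCC1 | intermediate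
6 | N,N-dimethylacetamide dimethyl acetal (1,1-dimethoxy-N,N-dimethylethanamine) | CC(OC)(OC)N(C)C | starting material
7 | N,N-dimethyl-1-{[(1S)-3-(prop-1-en-2-yl)cyclohex-2-en-1-yl]oxy}ethen-1-amine | C=C(C)C1=C[C@@H](OC(=C)N(C)C)CCC1 | intermediate
8 | 2-[(1R)-1-(prop-1-en-2-yl)cyclohex-2-en-1-yl]-N,N-dimethylacetamide | C=C(C)[C@@]1(CC(=O)N(C)C)CCCC=C1 | intermediate
9 | 2-[(1R)-4-oxo-1-(prop-1-en-2-yl)cyclohex-2-en-1-yl]-N,N-dimethylacetamide | C=C(C)[C@@]1(CC(=O)N(C)C)CCC(=O)C=C1 | intermediate
10 | lithium (4S)-4-[2-(dimethylamino)-2-oxoethyl]-4-(prop-1-en-2-yl)cyclohex-1-en-1-olate | C=C(C)[C@@]1(CC(=O)N(C)C)CCC([O-])=CC1.[Li+] | intermediate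
11 | (4S)-4-[2-(dimethylamino)-2-oxoethyl]-4-(prop-1-en-2-yl)cyclohex-1-en-1-yl trifluoromethanesulfonate | C=C(C)[C@@]1(CC(=O)N(C)C)CCC(OS(=O)(=O)C(F)(F)F)=CC1 | intermediate
12 | 2-[(1S)-4-methyl-1-(prop-1-en-2-yl)cyclohex-3-en-1-yl]-N,N-dimethylacetamide | C=C(C)[C@@]1(CC(=O)N(C)C)CCC(C)=CC1 | intermediate
13 | 2-[(1S,4S,6R)-1-methyl-4-(prop-1-en-2-yl)-7-oxabicyclo[4.1.0]heptan-4-yl]-N,N-dimethylacetamide (epoxide oxygen syn to the acetamide arm) | C=C(C)[C@@]1(CC(=O)N(C)C)CC[C@]2(C)O[C@@H]2C1 | intermediate
14 | 2-[(1R,3S,4S)-3-bromo-4-hydroxy-4-methyl-1-(prop-1-en-2-yl)cyclohexyl]-N,N-dimethylacetamide | C=C(C)[C@@]1(CC(=O)N(C)C)CC[C@](C)(O)[C@@H](Br)C1 | intermediate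
15 | 2-[(1R,3S,4S)-3-bromo-4-chloro-4-methyl-1-(prop-1-en-2-yl)cyclohexyl]-N,N-dimethylacetamide | C=C(C)[C@@]1(CC(=O)N(C)C)CC[C@](C)(Cl)[C@@H](Br)C1 | intermediate
16 | 1-[(1R,3S,4S)-3-bromo-4-chloro-4-methyl-1-(prop-1-en-2-yl)cyclohexyl]-4-(trimethylsilyl)but-3-yn-2-one | C=C(C)[C@@]1(CC(=O)C#C[Si](C)(C)C)CC[C@](C)(Cl)[C@@H](Br)C1 | intermediate
17 | 4-bromo-1-[(1R,3S,4S)-3-bromo-4-chloro-4-methyl-1-(prop-1-en-2-yl)cyclohexyl]but-3-yn-2-one | C=C(C)[C@@]1(CC(=O)C#CBr)CC[C@](C)(Cl)[C@@H](Br)C1 | intermediate
18 | (6R,8S,9S)-4,8-dibromo-9-chloro-5,5,9-trimethylspiro[5.5]undec-3-en-2-one | O=C1C[C@@]2(CC[C@](C)(Cl)[C@@H](Br)C2)C(C)(C)C(Br)=C1 | intermediate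
19 | {[(6S,8S,9S)-4,8-dibromo-9-chloro-5,5,9-trimethylspiro[5.5]undeca-1,3-dien-2-yl]oxy}trimethylsilane | C[Si](C)(C)OC1=C[C@@]2(CC[C@](C)(Cl)[C@@H](Br)C2)C(C)(C)C(Br)=C1 | intermediate
20 | (6S,8S,9S)-4,8-dibromo-9-chloro-1-[(dimethylamino)methyl]-5,5,9-trimethylspiro[5.5]undec-3-en-2-one (both epimers at the aminomethyl carbon) | CN(C)CC1C(=O)C=C(Br)C(C)(C)[C@]12CC[C@](C)(Cl)[C@@H](Br)C2 | intermediate
21 | {[(6S,8S,9S)-4,8-dibromo-9-chloro-5,5,9-trimethyl-2-oxospiro[5.5]undec-3-en-1-yl]methyl}trimethylammonium iodide (both epimers) | C[N+](C)(C)CC1C(=O)C=C(Br)C(C)(C)[C@]12CC[C@](C)(Cl)[C@@H](Br)C2.[I-] | intermediate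
22 | (6S,8S,9S)-4,8-dibromo-9-chloro-5,5,9-trimethyl-1-methylidenespiro[5.5]undec-3-en-2-one (CNP0349926.1) | C=C1C(=O)C=C(Br)C(C)(C)[C@]12CC[C@](C)(Cl)[C@@H](Br)C2 | target

Total step count: 14. Longest linear sequence: 14 steps (from 1).

## Steps least certain to work

**Step 12 (Proposed new method).** The iron hydride may reduce the bromoynone (conjugate reduction or loss of the alkynyl bromine) faster than it activates the alkene. Silyl radicals formed in the chain may abstract the secondary bromine. The alcohol co-solvent may add to the very electrophilic ynone. 5-exo closure at C9 may compete. All follow from asking a reductive radical system to tolerate a bromoalkyne, which is without precedent. The fallback uses known reaction types and runs from amide 15 to 18. Lithiated acetonitrile (LDA, MeCN, THF, −78 °C) would convert 15 into the β-keto nitrile F1. Iron hydride conditions, applied in the known way for radical cyclisation of an alkene onto a nitrile (6-exo-dig attack of the C11 radical on the nitrile carbon), would close ring B as the cyclic vinylogous amide F2, and aqueous HCl would hydrolyse it to the 1,3-diketone F3. Pyrrolidine should condense at the less hindered carbonyl group (C8) to give the enaminone F4. Oxalyl bromide then activates the remaining oxygen on C10 and bromide replaces it, giving the bromo iminium bromide F5, whose hydrolysis returns to the route at 18 with bromine on C10. The detour costs four extra operations, and the halogenation through the enaminone is what puts bromine on the hindered carbon that direct bromination of the diketone would avoid.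

**Step 7.** Face selection by the dioxirane may be incomplete, because an alkyl-substituted cyclohexene gives the catalyst less to hold than an aryl alkene and C6 offers no help. Epoxidation of the isopropenyl group may also compete. The fallback gives up reagent control for separation and recycling and runs from 12 to 14. NBS in aqueous acetone should add to the trisubstituted alkene only and give the two trans-diaxial bromohydrins, 14 and its diastereomer 2-[(1R,3R,4R)-3-bromo-4-hydroxy-4-methyl-1-(prop-1-en-2-yl)cyclohexyl]-N,N-dimethylacetamide F6. After chromatographic separation, zinc in acetic acid would return F6 to 12 for another pass, and 14 continues at step 9.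

**Step 9.** The activated tertiary alcohol may lose a proton to give alkenes instead of taking up chloride. The amide oxygen, which sits on the face where chloride must enter, may capture the bromonium ion across the ring. The fallback bypasses the epoxide and the bromohydrin and runs from 12 to 15. NBS with Et4NCl in CH2Cl2 at low temperature would bromochlorinate the ring alkene directly, giving 15 and its diastereomer 2-[(1R,3R,4R)-3-bromo-4-chloro-4-methyl-1-(prop-1-en-2-yl)cyclohexyl]-N,N-dimethylacetamide F7. The two are separated, F7 is returned to 12 with zinc, and 15 continues at step 10. This gives up face control but removes the substitution at the tertiary carbon.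

**Step 10.** Addition to the amide, whose carbonyl group sits beside a quaternary carbon, may be slow, and a longer or warmer reaction invites loss of HBr or HCl from ring A or ionisation of the tertiary chloride by BF3. The fallback goes through the aldehyde and runs from 15 to 16. Cp2Zr(H)Cl in THF would reduce the tertiary amide to the aldehyde 2-[(1R,3S,4S)-3-bromo-4-chloro-4-methyl-1-(prop-1-en-2-yl)cyclohexyl]acetaldehyde F8. Lithium (trimethylsilyl)acetylide at −78 °C would add to give the propargylic alcohols F9 as a mixture of carbinol epimers, and Dess–Martin periodinane would oxidise them to 16.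

## Further compounds

F1 | step 12 | 4-[(1R,3S,4S)-3-bromo-4-chloro-4-methyl-1-(prop-1-en-2-yl)cyclohexyl]-3-oxobutanenitrile | C=C(C)[C@@]1(CC(=O)CC#N)CC[C@](C)(Cl)[C@@H](Br)C1
F2 | step 12 | cyclic vinylogous amide: ring B closed, amino group on C10, carbonyl at C8 | NC1=CC(=O)C[C@@]2(CC[C@](C)(Cl)[C@@H](Br)C2)C1(C)C
F3 | step 12 | spiro 1,3-diketone: ring B with carbonyl groups at C8 and C10 | O=C1CC(=O)C[C@@]2(CC[C@](C)(Cl)[C@@H](Br)C2)C1(C)C
F4 | step 12 | pyrrolidine enaminone of F3: nitrogen on C8, carbonyl at C10 | O=C1C=C(N2CCCC2)C[C@@]3(CC[C@](C)(Cl)[C@@H](Br)C3)C1(C)C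
F5 | step 12 | bromo iminium bromide: bromine on C10, pyrrolidinium on C8 | BrC1=CC(=[N+]2CCCC2)C[C@@]3(CC[C@](C)(Cl)[C@@H](Br)C3)C1(C)C.[Br-]
F6 | step 7 | 2-[(1R,3R,4R)-3-bromo-4-hydroxy-4-methyl-1-(prop-1-en-2-yl)cyclohexyl]-N,N-dimethylacetamide | C=C(C)[C@@]1(CC(=O)N(C)C)CC[C@@](C)(O)[C@H](Br)C1
F7 | step 9 | 2-[(1R,3R,4R)-3-bromo-4-chloro-4-methyl-1-(prop-1-en-2-yl)cyclohexyl]-N,N-dimethylacetamide | C=C(C)[C@@]1(CC(=O)N(C)C)CC[C@@](C)(Cl)[C@H](Br)C1
F8 | step 10 | 2-[(1R,3S,4S)-3-bromo-4-chloro-4-methyl-1-(prop-1-en-2-yl)cyclohexyl]acetaldehyde | C=C(C)[C@@]1(CC=O)CC[C@](C)(Cl)[C@@H](Br)C1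
F9 | step 10 | 1-[(1R,3S,4S)-3-bromo-4-chloro-4-methyl-1-(prop-1-en-2-yl)cyclohexyl]-4-(trimethylsilyl)but-3-yn-2-ol (both carbinol epimers) | C=C(C)[C@@]1(CC(O)C#C[Si](C)(C)C)CC[C@](C)(Cl)[C@@H](Br)C1
A1 | alternative 1 | bromo ether bridged from the C7 oxygen to C3 (2-oxabicyclo[2.2.2]octane across ring A) with ring B bromoenone | C[C@]12CC[C@]3(C[C@@H]1Br)[C@@](C)(O2)C(=O)C=C(Br)C3(C)C
A2 | alternative 2 | 10-bromo ring B with C7 methylene and quaternary C6 carrying acetoxymethyl and ketal arms | C=C1CC[C@@H](Br)C(C)(C)[C@]1(COC(C)=O)CCC2(C)OCCO2
A3 | alternative 3 | 7,7-dimethylspiro[5.5]undec-1-ene-3,8-dione (spiro enone with ring B C10 ketone, one enantiomer) | O=C1C=C[C@@]2(CC1)CCCC(=O)C2(C)C
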